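## Retrosynthetic overview

1. Feature: the five imidazole ring atoms, N1(Me)–C2(N)–N3–C4–C5, are those of creatinine. Its C5 methylene lies next to N1–Me, where the 2-hydroxy-3,4-dimethoxybenzyl group sits. Its C4 carbonyl lies next to N3, where the 4-methoxybenzyl group sits.
2. Last bond made: the amidine C–N bond between the exocyclic nitrogen on C2 and the imidazoline-2,5-dione ring. It comes from the free 2-aminoimidazole and N-silylated 1-methylparabanic acid, which has one N–H and so takes up one silyl group.
3. Key disconnection: C4–CH2Ar, by Negishi coupling of the imidazol-4-yl triflate with 4-methoxybenzylzinc chloride. The triflate comes from aromatising O-triflation of the 5-benzyl glycocyamidine.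
4. C5–CH2Ar comes from Knoevenagel condensation of creatinine, N,N-di-Boc protection at the arylidene stage (no C5–H, so no enol carbonate) and hydrogenation. The phenol is carried as a MOM ether, because an aryl carbonate would sit within a six-membered reach of the C5 carbanion and invite acyl transfer.
5. Ring order: no ring is built. Both heterocycles and both arenes are bought, and the creatinine ring becomes aromatic in the triflation step.

Key step: step 7

Assumption: the arylidene geometry is left open because hydrogenation erases it, and both Boc groups are taken to end up on the exocyclic nitrogen, since a Boc group on N3 would be a labile acyl-imide that DMAP passes on.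

## Route

Step 1
Reactants: 1 2-hydroxy-3,4-dimethoxybenzaldehyde
Product: 2 3,4-dimethoxy-2-(methoxymethoxy)benzaldehyde
Conditions: NaH, DMF, 0 °C; MOMCl, 0 to 25 °C
Reagents that add atoms: chloromethyl methyl ether (MOMCl), COCCl
Why: Williamson-type O-alkylation of the sodium phenoxide with a very reactive chloromethyl ether masks the ortho phenol, which could otherwise attack the C4 carbonyl after the condensation, and the acetal later falls off under the same acid as the Boc groups.

Step 2
Reactants: 2 3,4-dimethoxy-2-(methoxymethoxy)benzaldehyde; 3 creatinine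
Product: 4 2-amino-5-[3,4-dimethoxy-2-(methoxymethoxy)benzylidene]-1-methyl-1,5-dihydro-4H-imidazol-4-one
Conditions: piperidine, n-BuOH, 110 °C; product collected by filtration
Reagents that add atoms: none
Why: Knoevenagel condensation, in which the C5 methylene between the C4 carbonyl and N1 is the only C–H acidic site of creatinine, piperidine activates the aldehyde as its iminium ion, and loss of water gives a sparingly soluble conjugated arylidene while the ethers are inert to amine base.

Step 3
Reactants: 4 2-amino-5-[3,4-dimethoxy-2-(methoxymethoxy)benzylidene]-1-methyl-1,5-dihydro-4H-imidazol-4-one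
Product: 5 di-tert-butyl {5-[3,4-dimethoxy-2-(methoxymethoxy)benzylidene]-1-methyl-4-oxo-4,5-dihydro-1H-imidazol-2-yl}imidodicarbonate
Conditions: Boc2O (3 equiv), DMAP (0.2 equiv), Et3N, THF–DMF, 25 to 40 °C
Reagents that add atoms: di-tert-butyl dicarbonate, CC(C)(C)OC(=O)OC(=O)OC(C)(C)C
Why: DMAP-catalysed N-acylation carried through to the imidodicarbonate is known for 2-aminoazoles and 2-aminoimidazolones, and at this stage C5 bears no hydrogen, so the ring cannot enolise and no enol carbonate can form.

Step 4
Reactants: 5 di-tert-butyl {5-[3,4-dimethoxy-2-(methoxymethoxy)benzylidene]-1-methyl-4-oxo-4,5-dihydro-1H-imidazol-2-yl}imidodicarbonate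
Product: 6 (±)-di-tert-butyl {5-[3,4-dimethoxy-2-(methoxymethoxy)benzyl]-1-methyl-4-oxo-4,5-dihydro-1H-imidazol-2-yl}imidodicarbonate
Conditions: H2 (1 atm), Pd/C, EtOAc, 25 °C
Reagents that add atoms: none
Why: Heterogeneous catalytic hydrogenation of a conjugated trisubstituted alkene is well known for 5-arylidene hydantoins and creatinines; C5 is formed racemic on purpose because step 5 makes it planar again, and aryl ethers, MOM and Boc groups are untouched under neutral conditions.

Step 5
Reactants: 6 (±)-di-tert-butyl {5-[3,4-dimethoxy-2-(methoxymethoxy)benzyl]-1-methyl-4-oxo-4,5-dihydro-1H-imidazol-2-yl}imidodicarbonate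
Product: 8 2-[bis(tert-butoxycarbonyl)amino]-5-[3,4-dimethoxy-2-(methoxymethoxy)benzyl]-1-methyl-1H-imidazol-4-yl trifluoromethanesulfonate, via potassium imidazol-4-olate 7 (not isolated)
Conditions: KN(SiMe3)2 (1.1 equiv), THF, −78 °C; PhNTf2 (1.2 equiv), −78 to 0 °C, under argon; Et3N-deactivated silica
Reagents that add atoms: N-phenylbis(trifluoromethanesulfonimide), O=S(=O)(N(c1ccccc1)S(=O)(=O)C(F)(F)F)C(F)(F)F
Why: Proposed new method: KN(SiMe3)2 removes the C5–H, which is acidified by the C4 carbonyl and by the gain of the 6π aromatic 4-oxidoimidazole 7 whose charge rests on O4 and C5 only, and the hard sulfonyl donor PhNTf2 should react at oxygen and fix the aromatic tautomer as 8; the closest known reactions are enolate O-triflation of ketones and lactams with N-aryltriflimides and the conversion of oxazol-4(5H)-ones and thiazol-4(5H)-ones into azol-4-yl triflates, but a 2-aminoimidazol-4-one has not been taken through it.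

Step 6
Reactants: 9 4-methoxybenzyl chloride
Product: 10 4-methoxybenzylzinc chloride (titrated THF solution)
Conditions: Zn dust, LiCl, THF, 0 to 25 °C
Reagents that add atoms: zinc, [Zn]
Why: Direct oxidative insertion of zinc into the benzylic C–Cl bond, with LiCl keeping the metal surface clear by solubilising the organozinc species, is a known preparation of benzylic zinc chlorides and is held at or below 25 °C to suppress Wurtz-type homocoupling.

Step 7
Reactants: 8 2-[bis(tert-butoxycarbonyl)amino]-5-[3,4-dimethoxy-2-(methoxymethoxy)benzyl]-1-methyl-1H-imidazol-4-yl trifluoromethanesulfonate; 10 4-methoxybenzylzinc chloride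
Product: 11 di-tert-butyl {5-[3,4-dimethoxy-2-(methoxymethoxy)benzyl]-4-(4-methoxybenzyl)-1-methyl-1H-imidazol-2-yl}imidodicarbonate
Conditions: Pd(OAc)2 (3 mol %), SPhos (6 mol %), 10 (1.5 equiv), THF, 25 to 50 °C
Reagents that add atoms: none
Why: The zinc reagent reduces Pd(OAc)2 to SPhos-ligated zerovalent palladium, which inserts into the C4–O bond of 8; the benzyl group then passes from zinc to divalent palladium and reductive elimination forms the C4–CH2 bond, a benzyl ligand offering no β-hydride pathway. This is a Negishi sp2–sp3 coupling of the type established for LiCl-solubilised benzylic zinc chlorides with heteroaryl halides and triflates, with oxazol-4-yl and thiazol-4-yl triflates as the nearest electrophiles. No ring is closed and no stereocentre is made. The step needs site selectivity, and the triflate is the only reactive C–X bond in 8 and marks the former carbonyl carbon, so the 4-methoxybenzyl group can only arrive at C4, next to N3 and remote from N1–Me. It also needs chemoselectivity: the imidodicarbonate leaves no N–H to quench the zinc reagent, weakens N3 and the exocyclic nitrogen as donors to palladium and makes the ring electron-poorer, which should speed oxidative addition, while carbamates, MOM and methyl ethers are inert to RZnCl. The bulky electron-rich biaryl phosphine is chosen because C4 is flanked by the C5 benzyl group.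

Step 8
Reactants: 11 di-tert-butyl {5-[3,4-dimethoxy-2-(methoxymethoxy)benzyl]-4-(4-methoxybenzyl)-1-methyl-1H-imidazol-2-yl}imidodicarbonate
Product: 12 6-{[2-amino-4-(4-methoxybenzyl)-1-methyl-1H-imidazol-5-yl]methyl}-2,3-dimethoxyphenol
Conditions: HCl (4 M in 1,4-dioxane), MeOH, 25 to 40 °C; aq. NaHCO3
Reagents that add atoms: none
Why: Acidolysis, in which both carbamates fragment through the tert-butyl cation and a carbamic acid that loses CO2, the MOM acetal is transacetalised by methanol (which also scavenges the cations and so spares the electron-rich arenes), and the acid-stable 2-aminoimidazolium salt is freed with NaHCO3.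

Step 9
Reactants: 12 6-{[2-amino-4-(4-methoxybenzyl)-1-methyl-1H-imidazol-5-yl]methyl}-2,3-dimethoxyphenol; 13 1-methylparabanic acid
Product: 15 pyronaamidine, via 1-methyl-3-(trimethylsilyl)parabanic acid 14 (not isolated)
Conditions: 13 (3 equiv), N,O-bis(trimethylsilyl)acetamide (3 equiv), MeCN, 80 °C, then evaporation; 12, toluene, 110 °C; aqueous work-up
Reagents that add atoms: none
Why: Addition–elimination condensation known for 2-aminoimidazoles of this alkaloid family: the exocyclic NH2 attacks the C4 carbonyl next to the silylated N3, which reacts as its O-silyl imidate tautomer and leaves as trimethylsilanol, whereas the C5 carbonyl next to N-methyl lacks this activation, so the 4-amino-1-methylimidazoline-2,5-dione regiochemistry of the target results.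

## Compound list

1 | 2-hydroxy-3,4-dimethoxybenzaldehyde | COc1ccc(C=O)c(O)c1OC | starting material
2 | 3,4-dimethoxy-2-(methoxymethoxy)benzaldehyde | COCOc1c(C=O)ccc(OC)c1OC | intermediate
3 | creatinine | CN1CC(=O)N=C1N | starting material
4 | 2-amino-5-[3,4-dimethoxy-2-(methoxymethoxy)benzylidene]-1-methyl-1,5-dihydro-4H-imidazol-4-one (alkene geometry open) | CN1C(N)=NC(=O)C1=Cc1ccc(OC)c(OC)c1OCOC | intermediate
5 | di-tert-butyl {5-[3,4-dimethoxy-2-(methoxymethoxy)benzylidene]-1-methyl-4-oxo-4,5-dihydro-1H-imidazol-2-yl}imidodicarbonate (alkene geometry open) | CN1C(N(C(=O)OC(C)(C)C)C(=O)OC(C)(C)C)=NC(=O)C1=Cc1ccc(OC)c(OC)c1OCOC | intermediate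
6 | (±)-di-tert-butyl {5-[3,4-dimethoxy-2-(methoxymethoxy)benzyl]-1-methyl-4-oxo-4,5-dihydro-1H-imidazol-2-yl}imidodicarbonate (racemic at C5) | CN1C(N(C(=O)OC(C)(C)C)C(=O)OC(C)(C)C)=NC(=O)C1Cc1ccc(OC)c(OC)c1OCOC | intermediate
7 | potassium 2-[bis(tert-butoxycarbonyl)amino]-5-[3,4-dimethoxy-2-(methoxymethoxy)benzyl]-1-methyl-1H-imidazol-4-olate | [K+].Cn1c(N(C(=O)OC(C)(C)C)C(=O)OC(C)(C)C)nc([O-])c1Cc1ccc(OC)c(OC)c1OCOC | intermediate
8 | 2-[bis(tert-butoxycarbonyl)amino]-5-[3,4-dimethoxy-2-(methoxymethoxy)benzyl]-1-methyl-1H-imidazol-4-yl trifluoromethanesulfonate | Cn1c(N(C(=O)OC(C)(C)C)C(=O)OC(C)(C)C)nc(OS(=O)(=O)C(F)(F)F)c1Cc1ccc(OC)c(OC)c1OCOC | intermediate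
9 | 4-methoxybenzyl chloride | COc1ccc(CCl)cc1 | starting material
10 | 4-methoxybenzylzinc chloride | COc1ccc(C[Zn]Cl)cc1 | intermediate
11 | di-tert-butyl {5-[3,4-dimethoxy-2-(methoxymethoxy)benzyl]-4-(4-methoxybenzyl)-1-methyl-1H-imidazol-2-yl}imidodicarbonate | Cn1c(N(C(=O)OC(C)(C)C)C(=O)OC(C)(C)C)nc(Cc2ccc(OC)cc2)c1Cc1ccc(OC)c(OC)c1OCOC | intermediate
12 | 6-{[2-amino-4-(4-methoxybenzyl)-1-methyl-1H-imidazol-5-yl]methyl}-2,3-dimethoxyphenol | Cn1c(N)nc(Cc2ccc(OC)cc2)c1Cc1ccc(OC)c(OC)c1O | intermediate
13 | 1-methylparabanic acid | CN1C(=O)NC(=O)C1=O | starting material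
14 | 1-methyl-3-(trimethylsilyl)parabanic acid | CN1C(=O)N([Si](C)(C)C)C(=O)C1=O | intermediate
15 | pyronaamidine | COc1ccc(Cc2nc(NC3=NC(=O)N(C)C3=O)n(C)c2Cc2ccc(OC)c(OC)c2O)cc1 | target

## Step count

- Total step count: 9
- Longest linear sequence: 8 (steps 1–5 and 7–9; step 6 is a one-step branch)

## Steps most likely to fail

**1. Step 5.** The anion may be consumed before sulfonylation, either by intermolecular Boc transfer to O4 or by oxidation at C5. The product may also lose its triflyl group by S–O cleavage on silica.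

The fallback sets out from 6 and comes back at 11, and uses only known reactions. Lactam 6 is thionated at C4 with Lawesson's reagent (THF, 25 to 50 °C) to (±)-di-tert-butyl {5-[3,4-dimethoxy-2-(methoxymethoxy)benzyl]-1-methyl-4-thioxo-4,5-dihydro-1H-imidazol-2-yl}imidodicarbonate F1. K2CO3 and MeI in acetone alkylate the soft sulfur of its ene-thiolate and give the aromatic di-tert-butyl {5-[3,4-dimethoxy-2-(methoxymethoxy)benzyl]-1-methyl-4-(methylthio)-1H-imidazol-2-yl}imidodicarbonate F2. Its C4–S bond lies α to N3 and is coupled with zinc reagent 10 under Pd(OAc)2 and SPhos. This is the known coupling of methylthio-substituted N-heterocycles with benzylic zinc chlorides, and it gives 11.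

**2. Step 7.** Oxidative addition at the flanked C4–O bond may be slower than attack of the zinc reagent at sulfur, which removes the triflyl group. It may also be slower than homocoupling of the benzylzinc chloride. Zinc salts may in addition strip a Boc group and expose an N–H that binds palladium.

The fallback sets out from 8 and comes back at 12. It replaces the sp3 zinc nucleophile by a non-nucleophilic arylboronic acid and brings in the methylene carbon as CO. Carbonylative Suzuki–Miyaura coupling of 8 with (4-methoxyphenyl)boronic acid (CO 1 atm, PdCl2(dppf), K2CO3, anisole, 80 °C) gives di-tert-butyl {5-[3,4-dimethoxy-2-(methoxymethoxy)benzyl]-4-(4-methoxybenzoyl)-1-methyl-1H-imidazol-2-yl}imidodicarbonate F3. NaBH4 in MeOH–THF reduces it to (±)-di-tert-butyl {5-[3,4-dimethoxy-2-(methoxymethoxy)benzyl]-4-[hydroxy(4-methoxyphenyl)methyl]-1-methyl-1H-imidazol-2-yl}imidodicarbonate F4. Ionic hydrogenation with Et3SiH and TFA in CH2Cl2 removes the doubly benzylic hydroxyl group and both Boc groups and the MOM group in the same operation, which gives 12.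

**3. Step 3.** The second acylation may stall at the mono-carbamate or place the second Boc group on N3. The imidodicarbonate may also shed a Boc group during purification.

The fallback sets out from 4 and comes back at 12. It uses a protecting group with one point of attachment that leaves no N–H.

- Heating 4 with N,N-dimethylformamide dimethyl acetal (toluene, 90 °C) gives N'-{5-[3,4-dimethoxy-2-(methoxymethoxy)benzylidene]-1-methyl-4-oxo-4,5-dihydro-1H-imidazol-2-yl}-N,N-dimethylformimidamide F5.
- Hydrogenation as in step 4 gives (±)-N'-{5-[3,4-dimethoxy-2-(methoxymethoxy)benzyl]-1-methyl-4-oxo-4,5-dihydro-1H-imidazol-2-yl}-N,N-dimethylformimidamide F6.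
- Triflation as in step 5 gives 5-[3,4-dimethoxy-2-(methoxymethoxy)benzyl]-2-{[(dimethylamino)methylidene]amino}-1-methyl-1H-imidazol-4-yl trifluoromethanesulfonate F7.
- Coupling with 10 as in step 7 gives N'-{5-[3,4-dimethoxy-2-(methoxymethoxy)benzyl]-4-(4-methoxybenzyl)-1-methyl-1H-imidazol-2-yl}-N,N-dimethylformimidamide F8.
- Aqueous HCl in MeOH at reflux hydrolyses the amidine and the MOM acetal together and gives 12.

## Further compounds

F1 | step 5 | (±)-di-tert-butyl {5-[3,4-dimethoxy-2-(methoxymethoxy)benzyl]-1-methyl-4-thioxo-4,5-dihydro-1H-imidazol-2-yl}imidodicarbonate | CN1C(N(C(=O)OC(C)(C)C)C(=O)OC(C)(C)C)=NC(=S)C1Cc1ccc(OC)c(OC)c1OCOC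
F2 | step 5 | di-tert-butyl {5-[3,4-dimethoxy-2-(methoxymethoxy)benzyl]-1-methyl-4-(methylthio)-1H-imidazol-2-yl}imidodicarbonate | Cn1c(N(C(=O)OC(C)(C)C)C(=O)OC(C)(C)C)nc(SC)c1Cc1ccc(OC)c(OC)c1OCOC
F3 | step 7 | di-tert-butyl {5-[3,4-dimethoxy-2-(methoxymethoxy)benzyl]-4-(4-methoxybenzoyl)-1-methyl-1H-imidazol-2-yl}imidodicarbonate | Cn1c(N(C(=O)OC(C)(C)C)C(=O)OC(C)(C)C)nc(C(=O)c2ccc(OC)cc2)c1Cc1ccc(OC)c(OC)c1OCOC
F4 | step 7 | (±)-di-tert-butyl {5-[3,4-dimethoxy-2-(methoxymethoxy)benzyl]-4-[hydroxy(4-methoxyphenyl)methyl]-1-methyl-1H-imidazol-2-yl}imidodicarbonate | Cn1c(N(C(=O)OC(C)(C)C)C(=O)OC(C)(C)C)nc(C(O)c2ccc(OC)cc2)c1Cc1ccc(OC)c(OC)c1OCOC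
F5 | step 3 | N'-{5-[3,4-dimethoxy-2-(methoxymethoxy)benzylidene]-1-methyl-4-oxo-4,5-dihydro-1H-imidazol-2-yl}-N,N-dimethylformimidamide | CN(C)/C=N/C1=NC(=O)C(=Cc2ccc(OC)c(OC)c2OCOC)N1C
F6 | step 3 | (±)-N'-{5-[3,4-dimethoxy-2-(methoxymethoxy)benzyl]-1-methyl-4-oxo-4,5-dihydro-1H-imidazol-2-yl}-N,N-dimethylformimidamide | CN(C)/C=N/C1=NC(=O)C(Cc2ccc(OC)c(OC)c2OCOC)N1C
F7 | step 3 | 5-[3,4-dimethoxy-2-(methoxymethoxy)benzyl]-2-{[(dimethylamino)methylidene]amino}-1-methyl-1H-imidazol-4-yl trifluoromethanesulfonate | CN(C)/C=N/c1nc(OS(=O)(=O)C(F)(F)F)c(Cc2ccc(OC)c(OC)c2OCOC)n1C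
F8 | step 3 | N'-{5-[3,4-dimethoxy-2-(methoxymethoxy)benzyl]-4-(4-methoxybenzyl)-1-methyl-1H-imidazol-2-yl}-N,N-dimethylformimidamide | CN(C)/C=N/c1nc(Cc2ccc(OC)cc2)c(Cc2ccc(OC)c(OC)c2OCOC)n1C
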